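The data are calculated on assumed constants; the scatter is artificial.

Target, the product wanted, is made and consumed at once: substrate feeds it and it leaks away to its isomer. So d[target]/dt is the rate of making minus the rate of using, and [target] peaks at the moment the two are equal. Before that moment the readings rise, and after it they fall. The flask differs from the north run in its substrate charge and in its longest time, 3.0 d against 4.00 d. The highest north reading stands at 0.167 d, earlier than either of those times, so the question that matters is the charge: does the percent curve move with it?

| flask | substrate | catalyst | remark | time |
|---|---|---|---|---|
| north | 60 mM | 6.4 mM | run made earlier |  |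
| south-west | 95 mM | 6.4 mM | run made earlier |  |
| south-east | 43 mM | 3.2 mM | run made earlier |  |
| flask | 43 mM | 6.4 mM |  | 3.0 d |

- north (time / d: target / %): 0.0417: 39.5; 0.0833: 55.1; 0.167: 61.2; 0.417: 55.0; 0.833: 46.2; 1.67: 38.0; 4.00: 35.3
- south-west (time / d: target / %): 0.0417: 41.2; 0.0833: 55.7; 0.167: 60.9; 0.417: 55.3; 0.833: 48.0; 1.67: 38.8; 4.00: 35.8
- south-east (time / d: target / %): 0.0417: 40.2; 0.125: 60.5; 0.417: 55.1; 1.25: 42.0; 4.00: 35.4

(readings scatter by 0.5 percentage points)

- the moment within 3.0 d at which there is most target
- the amount of target, in percent of the substrate charged, at that time

If making and using are both first-order, a larger charge scales both rates by one factor, their comparison at each moment is unchanged, and the percent at a given time stays put. The test is the charge exponent, the power of the substrate charge to which the percent of target at one time is proportional. It is read from the highest readings of the north and south-west runs, both at 0.167 d: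

charge exponent = ln(60.9% / 61.2%) / ln(95 mM / 60 mM) = −0.0107

Those two readings differ by 0.3 percentage points, less than the scatter of 0.5 points, so this reading of the exponent cannot be told from zero. My own reckoning carries the north peak to the flask, near 0.167 d:

best = 61.2% × (43 mM / 60 mM)^exponent = 61.4%

The forecast, holding that “the percent profile seems independent of both charges”, gives 61.3% (60.3% to 62.5%) at 0.165 d (0.13 d to 0.2 d).

The flask gives 61.2% at 0.168 d.

    target ⇌ isomer of the product (K = 1.40, k = 0.0400 /h)
    catalyst ⇌ dormant form (K = 0.370, k = 0.450 /h)
    substrate ⇌ target (K = 2.20, k = 0.630 /h)

The forecast stands on an exponent near zero; a run at another charge whose percent moves well beyond the scatter is what overturns it. A neighbouring flask, like this one but charged with 73 mM of substrate, offers that test. The exponent carries the flask's peak to it: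

61.2% × (73 mM / 43 mM)^exponent = 60.9%

That neighbouring flask reaches 61.2% at its highest, and at 3.0 d it holds 16.2% substrate and 35.7% target.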